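## Structural features

The target is a B-type proanthocyanidin dimer: an epicatechin 3-O-gallate unit (rings A, C, B) is joined through C4 to C8' of an epigallocatechin 3-O-gallate unit (rings D, F, E), and each C3 oxygen carries a 3,4,5-trihydroxybenzoyl ester. Ring C holds three contiguous stereocentres, C2, C3 and C4 (all R; 2,3-cis, 3,4-trans), and ring F holds two, C2' and C3' (both R, cis). Fifteen free phenols (one catechol and three pyrogallol groups among them) make the compound sensitive to air and base. The gallate esters migrate or hydrolyse under basic conditions, and the doubly benzylic C4–C8' bond ionises at C4 in acid. The real difficulty is C4, a methine that carries two phloroglucinol-type rings, must stand trans to O3 in a 2,3-cis flavan, and must be bonded to C8' and not C6'. The route exploits the fact that rings A and D are both 2,4,6-trioxygenated aryl groups on C4. Before O1–C8a exists they can be two identical 2-fluoro-4,6-dioxygenated phenyl groups, so C4 is not a stereocentre until the C2 oxygen displaces fluoride from one of them. The fluorine left on the other ring is then used twice, to acidify C4a'–H for metalation and as the leaving group at C8a' when ring F is closed.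

## Logic of the disconnections

38 ⇒ 37. All fifteen phenolic O–H bonds are traced back to O–benzyl bonds, so the last step is one neutral hydrogenolysis. This keeps the air- and base-sensitive polyphenol out of every earlier step. It demands that nothing in 37 other than the benzyl ethers is reduced.

37 ⇒ 35 + 36. The two ester C–O bonds at O3 and O3' are cut because gallate esters would not survive the alkoxide and organolithium steps. Both acyl groups come from one acid, 36. The forward step has to acylate two axial secondary hydroxyls, one of them next to the C4 aryl group.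

35 ⇒ 33. O3 and O3' are masked as allyl ethers, a group that does not migrate to a neighbouring alkoxide and is not lost with the benzyl ethers. The forward step must remove two hindered allyl groups without strong acid (C4–C8') or strong base (C4–H).

33 ⇒ 31. Ring F is opened at O1'–C8a'. The lower flavan becomes an open chain on ring D, and the fluorine that ring D kept from the key step becomes the leaving group. The forward step is an alkoxide SNAr at a fluoride flanked by two carbon substituents, with O3' blocked so that only the six-membered ring can form.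

31 ⇒ 30 ⇒ 29 ⇒ 21 + 27. The C4a'–C4' bond is cut, which divides the molecule into two fragments of similar size, each with its stereocentres in place. The forward steps need site-selective lithiation of 21 next to fluorine, addition to 27 without loss of its configuration, and removal of the C4' oxygen without touching C3' or the C4–C8' bond.

21 ⇒ 19 (key). The O1–C8a bond is cut. Ring C and the C4 stereocentre disappear together, and C4 now carries two identical fluoroaryl groups, so one simple arene, 3, supplies both ring A and ring D. The forward step must choose between two diastereotopic aryl groups under the control of C2 and C3.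

19 ⇒ 18 ⇒ 17 ⇒ 13 + 3 (twice). Both C4–aryl bonds are cut at once and C4 becomes an ester carbon. The gain is that 13 holds all the chirality and the aryl part is achiral. Forward, the ester must take two hindered aryl groups without enolisation next to C3, and the tertiary hydroxyl must be removed while the benzylic C2–O bond stays.

13 ⇒ 12 ⇒ 11 ⇒ 7 + 8, and 27 ⇒ 26 ⇒ 25 ⇒ 24 ⇒ 7 + 22. The C2–C3 and C2'–C3' bonds are aldol bonds between a glycolate and an aromatic aldehyde. One enolate precursor, 7, serves both halves and sets four of the five stereocentres, and the oxygen at C3 (C3') enters already differentiated from the oxygen at C2 (C2'). The forward step needs a syn-selective glycolate aldol of defined absolute sense.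

7 ⇒ 4 + 5, and 3 ⇒ 1. The N-acyl bond and two aryl–O bonds are cut to reach purchasable materials.

## Other disconnections considered

Alternative 1: The cut takes the oxygen pairs at C2/C3 and C2'/C3' back to two oxirane rings in A1, and these to the two Z double bonds of A2. In the forward step chloro[N,N'-bis(3,5-di-tert-butylsalicylidene)-1,2-cyclohexanediaminato]manganese with NaOCl would epoxidise both double bonds of A2 in one operation to give A1. After removal of the two silyl groups, each phenol would open its oxirane at the benzylic carbon with inversion, which for a cis-oxirane leads to the 2,3-cis arrangement of rings C and F.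
- In its favour: four of the five stereocentres come from one catalytic operation without an auxiliary. O3 and O3' appear as free hydroxyls ready for galloylation, so no allyl ethers and no deallylation are needed; on these two points it is better than the chosen plan.
- Against it here: C4 must already be a single enantiomer in A2, and the plan offers no way to set it. The upper double bond is allylic to C4, so catalyst and substrate control may oppose each other. Z-styrenes with electron-rich aryl groups can lose cis geometry through a stepwise radical pathway in oxo-manganese epoxidation. Hypochlorite can chlorinate the two phloroglucinol-type rings. Each oxirane can also open at its non-benzylic carbon in a five-membered closure.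
- Comparison: on structure it handles C2, C3, C2' and C3' well but leaves the hardest centre, C4, open, whereas the chosen plan creates C4 in its key step. On mechanism it relies on catalyst control at two unlike alkenes and on 6-endo over 5-exo opening, against substrate control in a chair-like ring closure. On step economy it would be shorter from A2 onward, but an enantioselective route to A2 is not in hand and would add an uncertain number of steps.

Alternative 2: The cut is the C4a–C8a bond. Ring A of A3 is taken apart to the open-chain 3,5-dioxo ester A4, which carries the finished lower flavan and the C2/C3 oxygen pair. In the forward step NaOMe would close A4 by attack of the C4a methylene on the ester carbonyl, and tautomerisation of the new six-membered ring would give the phloroglucinol A3. Ring C would then be closed from one of the two equivalent ortho phenols onto C2 with inversion, after selective removal of the triethylsilyl group.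
- In its favour: the lower unit enters as a complete flavan, so no metalation and no second ring closure are needed on a finished dimer; this is better than the chosen plan on convergency. There is no SNAr on an electron-rich fluoroarene, and no regiochemical question on ring A because A3 is symmetric about the C4 substituent.
- Against it here: ring A is an achiral arene that the chosen plan obtains almost for free, so constructing it costs steps. The least acidic position of A4 (C4a) must act as the nucleophile while the doubly activated C6 and C8 methylenes are deprotonated first. Lactonisation through an enol oxygen competes with C-acylation. The three new phenols must be protected before galloylation. A4 itself still requires a stereoselective C4–C8' bond formation.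
- Comparison: on structure it spends its key step on the simplest ring. On mechanism the regiochemistry of enolate acylation is less secure than an intramolecular SNAr, although the later closure of ring C with inversion is as well precedented as anything in the chosen plan. On step economy it is longer.

Alternative 3: The cut goes through C3–C4 and O1–C2. A5 is divided into the diaryl carbinol A6 (ring A with a free ortho phenol, ring D as part of the finished lower flavan) and the ketone A7, which already carries the galloyl ester. In the forward step a chiral BINOL-derived phosphoric acid would take water from A6 to give the ring A ortho-quinone methide A8, the enol of A7 would add to C4, and the phenol would close onto the ketone carbon to give the hemiketal A5. Reduction at C2 with Et3SiH and a Lewis acid would complete ring C.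
- In its favour: two bonds and ring C are formed from two large fragments in one step, the C3 ester is present from the start so O3 needs no protecting group, and the lower unit enters intact. On step economy and convergency it is better than the chosen plan. In the reduction the neighbouring acyloxy group could shield one face of the C2 oxocarbenium ion and favour the 2,3-cis isomer.
- Against it here: A7 is a weak enol donor compared with the 1,3-dicarbonyl compounds and enamides usually combined with such quinone methides. A8 is already chiral, so the acid may be mismatched. C3, C4 and then C2 depend on one catalyst and one hydride delivery. The acyloxy ketone and the hemiketal are prone to acyl migration and elimination.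
- Comparison: on structure it is the most direct of the four plans. On mechanism it relies on an enol reactivity and a three-centre stereocontrol that are not secured, where the chosen plan uses auxiliary control for four centres and a ring-closure preference for the fifth. On step economy it wins if the key step and the C2 reduction are selective.

Key step: step 9

Assumption: (allyloxy)acetic acid, 3,4-bis(benzyloxy)benzaldehyde, 3,4,5-tris(benzyloxy)benzaldehyde and 3,4,5-tris(benzyloxy)benzoic acid are taken as purchasable; otherwise each is one or two routine steps from allyl alcohol/bromoacetic acid, 3,4-dihydroxybenzaldehyde, 3,4,5-trihydroxybenzaldehyde and gallic acid.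

Remark on structure and naming: the key-step precursor 19 has a three-carbon chain (C2–C3–C4 of the flavan) and is a 2-(allyloxy)-1-aryl-3,3-diarylpropan-1-ol with the syn (1R,2R) configuration; a butane-based name with the allyloxy group on C3 and the aryl pair on C4 would not describe it. Its carbinol oxygen is carried as a silyl ether through the aryl additions and the deoxygenation and is freed only just before the key step.

Remark on numbering: the Z-boron enolate 9 arises from the same enolisation of 7 in steps 3 and 10; it is entered once, at step 3, where it first forms.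

## Route

Step 1
Reactants: 1 1,3,5-trifluorobenzene
Product: 3 1,3-bis(benzyloxy)-5-fluorobenzene, via 1-(benzyloxy)-3,5-difluorobenzene 2 (not isolated)
Conditions: BnOH (2.1 equiv), NaH, NMP, 0 °C to 90 °C
Reagents that add atoms: benzyl alcohol, OCc1ccccc1
Why: Twofold nucleophilic aromatic substitution (addition–elimination) of fluoride by benzyloxide. Each alkoxy group that enters replaces an activating fluorine, so the third substitution is much slower and the reaction can be held at the monofluoride.

Step 2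
Reactants: 4 (allyloxy)acetic acid; 5 (S)-4-benzyloxazolidin-2-one
Product: 7 (S)-3-[(allyloxy)acetyl]-4-benzyloxazolidin-2-one, via mixed pivalic anhydride 6 (not isolated)
Conditions: t-BuCOCl, Et3N, THF, −20 °C; then 5, LiCl, rt
Reagents that add atoms: none
Why: N-acylation of the oxazolidinone through a mixed anhydride. LiCl makes the oxazolidinone N–H acidic enough for triethylamine, and attack occurs at the unhindered glycolyl carbonyl and not at the pivaloyl one.

Step 3
Reactants: 7 (S)-3-[(allyloxy)acetyl]-4-benzyloxazolidin-2-one; 8 3,4-bis(benzyloxy)benzaldehyde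
Product: 11 (S)-3-[(2S,3R)-2-(allyloxy)-3-[3,4-bis(benzyloxy)phenyl]-3-hydroxypropanoyl]-4-benzyloxazolidin-2-one, via dibutylboron Z-enolate 9 (not isolated), via dibutylboron aldolate 10 (not isolated)
Conditions: Bu2BOTf, Et3N, CH2Cl2, −78 to 0 °C; 8, −78 to 0 °C; pH 7 buffer, MeOH, H2O2, 0 °C
Reagents that add atoms: none
Why: Evans syn-glycolate aldol. Soft enolisation gives the Z-boron enolate, which reacts through a closed Zimmerman–Traxler chair on the enolate face away from the benzyl group of the auxiliary. This sets the allyloxy carbon as 2S and the carbinol carbon as 3R (syn), the future C3 and C2 of ring C.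

Step 4
Reactants: 11 syn aldol adduct
Product: 12 (S)-3-[(2S,3R)-2-(allyloxy)-3-[3,4-bis(benzyloxy)phenyl]-3-[(tert-butyldimethylsilyl)oxy]propanoyl]-4-benzyloxazolidin-2-one
Conditions: TBSOTf, 2,6-lutidine, CH2Cl2, −78 to 0 °C
Reagents that add atoms: tert-butyldimethylsilyl trifluoromethanesulfonate, CC(C)(C)[Si](C)(C)OS(=O)(=O)C(F)(F)F
Why: Silylation of a secondary alcohol. The silyl ether blocks retro-aldol cleavage and keeps the carbinol oxygen out of steps 5 to 7.

Step 5
Reactants: 12 silylated imide
Product: 13 methyl (2S,3R)-2-(allyloxy)-3-[3,4-bis(benzyloxy)phenyl]-3-[(tert-butyldimethylsilyl)oxy]propanoate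
Conditions: MeMgBr, MeOH, CH2Cl2, 0 °C
Reagents that add atoms: methanol, CO
Why: Transesterification with bromomagnesium methoxide formed in the flask. It attacks the exocyclic imide carbonyl and is too weakly basic to epimerise C2 or eliminate the silyloxy group; the auxiliary 5 is recovered.

Step 6
Reactants: 13 methyl ester; 3 1,3-bis(benzyloxy)-5-fluorobenzene (2.8 equiv)
Product: 17 (2S,3R)-2-(allyloxy)-3-[3,4-bis(benzyloxy)phenyl]-1,1-bis[2,4-bis(benzyloxy)-6-fluorophenyl]-3-[(tert-butyldimethylsilyl)oxy]propan-1-ol, via aryllithium 14 (not isolated), via arylcerium dichloride 15 (not isolated), via aryl ketone 16 (not isolated)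
Conditions: 3, lithium 2,2,6,6-tetramethylpiperidide (LiTMP, 2.6 equiv, from 2,2,6,6-tetramethylpiperidine and n-BuLi), THF, −78 °C; CeCl3, −78 °C; then 13, −78 to −40 °C
Reagents that add atoms: none
Why: Lithium amide metalation of 3 at its most acidic C–H, the one flanked by fluorine and benzyloxy (an amide base does not deprotonate the position between the two alkoxy groups or the benzylic O–CH2 groups), transmetalation to the less basic organocerium reagent, and double addition to the ester through the ketone. The arene is kept in slight excess over the base so that no free amide meets the enolisable ester, cerium suppresses enolisation of the intermediate alkoxy ketone, and staying below −40 °C prevents loss of LiF to an aryne.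

Step 7
Reactants: 17 tertiary bis(aryl)carbinol
Product: 18 tert-butyl{[(1R,2R)-2-(allyloxy)-1-[3,4-bis(benzyloxy)phenyl]-3,3-bis[2,4-bis(benzyloxy)-6-fluorophenyl]propyl]oxy}dimethylsilane
Conditions: Et3SiH (10 equiv), CF3CO2H, CH2Cl2, −20 to 0 °C
Reagents that add atoms: none
Why: Ionic hydrogenation. The acid ionises the tertiary carbinol to a diarylcarbenium ion stabilised by four ortho/para benzyloxy groups, and the silane delivers hydride. The mono-aryl benzylic silyl ether ionises far more slowly, and the excess silane should trap the cation before the neighbouring proton is lost. The carbon formed is not stereogenic.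

Step 8
Reactants: 18 silyl ether
Product: 19 (1R,2R)-2-(allyloxy)-1-[3,4-bis(benzyloxy)phenyl]-3,3-bis[2,4-bis(benzyloxy)-6-fluorophenyl]propan-1-ol
Conditions: Bu4NF, AcOH, THF, 0 °C to rt
Reagents that add atoms: none
Why: Fluoride-mediated desilylation. The acetic acid buffer prevents the freed alkoxide from starting an uncontrolled ring closure.

Step 9
Reactants: 19 bis(fluoroaryl) alcohol
Product: 21 (2R,3R,4R)-3-(allyloxy)-5,7-bis(benzyloxy)-2-[3,4-bis(benzyloxy)phenyl]-4-[2,4-bis(benzyloxy)-6-fluorophenyl]chromane, via potassium alkoxide 20 (not isolated)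
Conditions: KN(SiMe3)2 (1.1 equiv), THF/DMF, 0 °C to rt
Reagents that add atoms: none
Why: Proposed new method: KN(SiMe3)2 deprotonates the C2 hydroxyl, and the alkoxide 20 adds to the fluorine-bearing carbon of one of the two 2,4-bis(benzyloxy)-6-fluorophenyl groups to give a Meisenheimer-type adduct that expels fluoride; the closest known reaction type is the intramolecular SNAr of ortho-fluoroaryl alkoxides to chromans, which has not been used to choose between two diastereotopic fluoroarenes on one carbon. Ring C closes in a six-membered mode by ipso attack (6-exo-trig when C8a=C8 is counted as the acceptor double bond), and C8a–O1 is the only skeletal bond formed. The new stereocentre C4 is set by substrate control: in the chair-like transition state ring B on C2 is equatorial, the C3 allyloxy group is therefore axial, and the aryl group that does not react sits pseudoaxial on the opposite face, trans to O3. The step needs group selectivity between the two aryl rings, and this rests on two destabilising contacts in the path to the 3,4-cis isomer: a pseudoequatorial spectator aryl group would lie against the C5 benzyloxy group of the forming chroman (peri strain), and the other half-chair would place it 1,3-diaxial to ring B. It also needs attack by the C2 oxygen only, which the allyl ether on O3 secures because it can neither migrate nor close a five-membered ring. Both benzyloxy groups are meta to fluorine and do not deactivate the ipso carbon by resonance, and C2 keeps its configuration because its C–O bond is not broken. The fluorine of the spectator ring stays in place and marks C8a' for the closure of ring F.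

Step 10
Reactants: 7 (S)-3-[(allyloxy)acetyl]-4-benzyloxazolidin-2-one; 22 3,4,5-tris(benzyloxy)benzaldehyde
Product: 24 (S)-3-[(2S,3R)-2-(allyloxy)-3-hydroxy-3-[3,4,5-tris(benzyloxy)phenyl]propanoyl]-4-benzyloxazolidin-2-one, via dibutylboron aldolate 23 (not isolated)
Conditions: Bu2BOTf, Et3N, CH2Cl2, −78 to 0 °C; 22, −78 to 0 °C; pH 7 buffer, MeOH, H2O2, 0 °C
Reagents that add atoms: none
Why: Evans syn-glycolate aldol run exactly as step 3: a second portion of 7 is enolised to the same Z-boron enolate 9, which adds to 22 through the same Zimmerman–Traxler chair. The auxiliary sets the future C3' (2S here) and C2' (3R here) of ring F.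

Step 11
Reactants: 24 syn aldol adduct of the pyrogallol series
Product: 25 (S)-3-[(2S,3R)-2-(allyloxy)-3-[(tert-butyldimethylsilyl)oxy]-3-[3,4,5-tris(benzyloxy)phenyl]propanoyl]-4-benzyloxazolidin-2-one
Conditions: TBSOTf, 2,6-lutidine, CH2Cl2, −78 to 0 °C
Reagents that add atoms: tert-butyldimethylsilyl trifluoromethanesulfonate, CC(C)(C)[Si](C)(C)OS(=O)(=O)C(F)(F)F
Why: Silylation of the secondary alcohol, as in step 4.

Step 12
Reactants: 25 silylated imide
Product: 26 methyl (2S,3R)-2-(allyloxy)-3-[(tert-butyldimethylsilyl)oxy]-3-[3,4,5-tris(benzyloxy)phenyl]propanoate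
Conditions: MeMgBr, MeOH, CH2Cl2, 0 °C
Reagents that add atoms: methanol, CO
Why: Transesterification with bromomagnesium methoxide, as in step 5; the auxiliary is recovered.

Step 13
Reactants: 26 methyl ester
Product: 27 (2S,3R)-2-(allyloxy)-3-[(tert-butyldimethylsilyl)oxy]-3-[3,4,5-tris(benzyloxy)phenyl]propanal
Conditions: i-Bu2AlH (1.1 equiv), CH2Cl2, −78 °C; aq. KNaC4H4O6
Reagents that add atoms: none
Why: Half-reduction of an alkoxy ester. The aluminium-chelated tetrahedral intermediate persists at −78 °C and releases the aldehyde only on work-up. The aldehyde is used at once so that its alkoxy-bearing centre cannot epimerise.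

Step 14
Reactants: 21 4-(fluoroaryl)flavan; 27 aldehyde
Product: 29 (2R,3R,4R)-3-(allyloxy)-5,7-bis(benzyloxy)-2-[3,4-bis(benzyloxy)phenyl]-4-{4,6-bis(benzyloxy)-2-fluoro-3-[(2R,3R)-2-(allyloxy)-3-[(tert-butyldimethylsilyl)oxy]-1-hydroxy-3-[3,4,5-tris(benzyloxy)phenyl]propyl]phenyl}chromane (both epimers at the new carbinol carbon), via ring D aryllithium 28 (not isolated)
Conditions: 21 (1.3 equiv), lithium 2,2,6,6-tetramethylpiperidide (LiTMP, 1.2 equiv, from 2,2,6,6-tetramethylpiperidine and n-BuLi), THF, −78 °C; then 27 (1.0 equiv), −78 °C; AcOH quench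
Reagents that add atoms: none
Why: Fluorine-directed ortho-metalation followed by 1,2-addition to an aldehyde. The ring D C–H between fluorine and benzyloxy (C4a') is the most acidic aryl position and is the one a lithium amide removes, whereas the positions flanked by two oxygen substituents (C6, C8 and C6') and the benzylic and allylic O–CH2 groups are left alone; 21 is kept in excess over the base so that no amide remains to enolise 27, and at −78 °C the aryllithium does not lose LiF. The new carbinol centre C4' is formed as a mixture and is removed in step 15.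

Step 15
Reactants: 29 ring D carbinol
Product: 30 (2R,3R,4R)-3-(allyloxy)-5,7-bis(benzyloxy)-2-[3,4-bis(benzyloxy)phenyl]-4-{4,6-bis(benzyloxy)-2-fluoro-3-[(2R,3R)-2-(allyloxy)-3-[(tert-butyldimethylsilyl)oxy]-3-[3,4,5-tris(benzyloxy)phenyl]propyl]phenyl}chromane
Conditions: Et3SiH (10 equiv), CF3CO2H, CH2Cl2, −40 to −10 °C
Reagents that add atoms: none
Why: Ionic hydrogenation of a secondary benzylic alcohol. Ortho and para benzyloxy groups let it ionise under dilute acid at low temperature, which spares the C4–C8' bond and the silyl, allyl and benzyl ethers. The secondary cation is electrophilic enough to take hydride before it can lose the C3' proton.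

Step 16
Reactants: 30 deoxygenated silyl ether
Product: 31 (2R,3R,4R)-3-(allyloxy)-5,7-bis(benzyloxy)-2-[3,4-bis(benzyloxy)phenyl]-4-{4,6-bis(benzyloxy)-2-fluoro-3-[(2R,3R)-2-(allyloxy)-3-hydroxy-3-[3,4,5-tris(benzyloxy)phenyl]propyl]phenyl}chromane
Conditions: Bu4NF, AcOH, THF, rt
Reagents that add atoms: none
Why: Buffered fluoride desilylation frees the C2' hydroxyl without generating a reactive alkoxide.

Step 17
Reactants: 31 fluoroaryl alcohol
Product: 33 (2R,3R,4R)-3-(allyloxy)-4-[(2R,3R)-3-(allyloxy)-5,7-bis(benzyloxy)-2-[3,4,5-tris(benzyloxy)phenyl]chroman-8-yl]-5,7-bis(benzyloxy)-2-[3,4-bis(benzyloxy)phenyl]chromane, via potassium alkoxide 32 (not isolated)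
Conditions: KN(SiMe3)2 (1.2 equiv), THF/DMF, 0 to 40 °C
Reagents that add atoms: none
Why: Intramolecular SNAr of an ortho-fluoroaryl alkoxide to a chroman. The C2' alkoxide displaces the one remaining fluoride at C8a' in a six-membered closure, so no group selection is involved. C2' keeps its configuration because its C–O bond is not broken, and the allyl ether on O3' excludes the five-membered alternative.

Step 18
Reactants: 33 bis(allyl ether)
Product: 35 (2R,3R,4R)-5,7-bis(benzyloxy)-2-[3,4-bis(benzyloxy)phenyl]-4-[(2R,3R)-5,7-bis(benzyloxy)-3-hydroxy-2-[3,4,5-tris(benzyloxy)phenyl]chroman-8-yl]chroman-3-ol, via bis(prop-1-enyl) ether 34 (not isolated)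
Conditions: [Ir(cod)(PMePh2)2]PF6 (cat., activated with H2, then Ar), THF, rt; then 0.1 M HCl, THF/H2O, rt
Reagents that add atoms: none
Why: Iridium-catalysed isomerisation of both allyl ethers to prop-1-enyl ethers under neutral conditions, then mild acid hydrolysis of the enol ethers. This avoids the strong base that would endanger C4–H and the strong acid that would endanger C4–C8', and leaves the benzyl ethers intact.

Step 19
Reactants: 35 diol; 36 3,4,5-tris(benzyloxy)benzoic acid (4 equiv)
Product: 37 (2R,3R,4R)-5,7-bis(benzyloxy)-2-[3,4-bis(benzyloxy)phenyl]-4-[(2R,3R)-5,7-bis(benzyloxy)-3-{[3,4,5-tris(benzyloxy)benzoyl]oxy}-2-[3,4,5-tris(benzyloxy)phenyl]chroman-8-yl]chroman-3-yl 3,4,5-tris(benzyloxy)benzoate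
Conditions: DCC, DMAP, CH2Cl2, rt
Reagents that add atoms: none
Why: Steglich esterification. The acylpyridinium intermediate is reactive enough for the two axial secondary hydroxyls, and excess acid with a long reaction time allows for the hindered O3 next to the C4 aryl group.

Step 20
Reactants: 37 pentadecabenzyl digallate
Product: 38 (2R,3R,4R)-2-(3,4-dihydroxyphenyl)-5,7-dihydroxy-4-[(2R,3R)-5,7-dihydroxy-3-[(3,4,5-trihydroxybenzoyl)oxy]-2-(3,4,5-trihydroxyphenyl)chroman-8-yl]chroman-3-yl 3,4,5-trihydroxybenzoate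
Conditions: H2 (1 atm), Pd(OH)2/C, THF/MeOH/H2O, rt; filtration under Ar, lyophilisation
Reagents that add atoms: none
Why: Hydrogenolysis of all fifteen benzyl ethers under neutral conditions. The esters, the ring ether bonds and the C4–C8' bond are not cleaved at ambient pressure and temperature, and no stereocentre is touched.

## Compound list

1 | 1,3,5-trifluorobenzene | Fc1cc(F)cc(F)c1 | starting material
2 | 1-(benzyloxy)-3,5-difluorobenzene | Fc1cc(F)cc(OCc2ccccc2)c1 | intermediate
3 | 1,3-bis(benzyloxy)-5-fluorobenzene | Fc1cc(OCc2ccccc2)cc(OCc2ccccc2)c1 | intermediate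
4 | (allyloxy)acetic acid | C=CCOCC(=O)O | starting material
5 | (S)-4-benzyloxazolidin-2-one | O=C1N[C@@H](Cc2ccccc2)CO1 | starting material
6 | (allyloxy)acetic pivalic anhydride | C=CCOCC(=O)OC(=O)C(C)(C)C | intermediate
7 | (S)-3-[(allyloxy)acetyl]-4-benzyloxazolidin-2-one | C=CCOCC(=O)N1[C@@H](Cc2ccccc2)COC1=O | intermediate
8 | 3,4-bis(benzyloxy)benzaldehyde | O=Cc1ccc(OCc2ccccc2)c(OCc2ccccc2)c1 | starting material
9 | dibutylboron (Z)-enolate of 7 | CCCCB(CCCC)O/C(=C\OCC=C)N1[C@@H](Cc2ccccc2)COC1=O | intermediate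
10 | dibutylboron aldolate of 11 | CCCCB(CCCC)O[C@H](c1ccc(OCc2ccccc2)c(OCc2ccccc2)c1)[C@H](OCC=C)C(=O)N1[C@@H](Cc2ccccc2)COC1=O | intermediate
11 | (S)-3-[(2S,3R)-2-(allyloxy)-3-[3,4-bis(benzyloxy)phenyl]-3-hydroxypropanoyl]-4-benzyloxazolidin-2-one | O[C@H](c1ccc(OCc2ccccc2)c(OCc2ccccc2)c1)[C@H](OCC=C)C(=O)N1[C@@H](Cc2ccccc2)COC1=O | intermediate
12 | (S)-3-[(2S,3R)-2-(allyloxy)-3-[3,4-bis(benzyloxy)phenyl]-3-[(tert-butyldimethylsilyl)oxy]propanoyl]-4-benzyloxazolidin-2-one | CC(C)(C)[Si](C)(C)O[C@H](c1ccc(OCc2ccccc2)c(OCc2ccccc2)c1)[C@H](OCC=C)C(=O)N1[C@@H](Cc2ccccc2)COC1=O | intermediate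
13 | methyl (2S,3R)-2-(allyloxy)-3-[3,4-bis(benzyloxy)phenyl]-3-[(tert-butyldimethylsilyl)oxy]propanoate | CC(C)(C)[Si](C)(C)O[C@H](c1ccc(OCc2ccccc2)c(OCc2ccccc2)c1)[C@H](OCC=C)C(=O)OC | intermediate
14 | [2,4-bis(benzyloxy)-6-fluorophenyl]lithium | [Li]c1c(F)cc(OCc2ccccc2)cc1OCc1ccccc1 | intermediate
15 | [2,4-bis(benzyloxy)-6-fluorophenyl]cerium dichloride | Cl[Ce](Cl)c1c(F)cc(OCc2ccccc2)cc1OCc1ccccc1 | intermediate
16 | (2S,3R)-2-(allyloxy)-3-[3,4-bis(benzyloxy)phenyl]-1-[2,4-bis(benzyloxy)-6-fluorophenyl]-3-[(tert-butyldimethylsilyl)oxy]propan-1-one | CC(C)(C)[Si](C)(C)O[C@H](c1ccc(OCc2ccccc2)c(OCc2ccccc2)c1)[C@H](OCC=C)C(=O)c1c(F)cc(OCc2ccccc2)cc1OCc1ccccc1 | intermediate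
17 | (2S,3R)-2-(allyloxy)-3-[3,4-bis(benzyloxy)phenyl]-1,1-bis[2,4-bis(benzyloxy)-6-fluorophenyl]-3-[(tert-butyldimethylsilyl)oxy]propan-1-ol | CC(C)(C)[Si](C)(C)O[C@H](c1ccc(OCc2ccccc2)c(OCc2ccccc2)c1)[C@H](OCC=C)C(O)(c1c(F)cc(OCc2ccccc2)cc1OCc1ccccc1)c1c(F)cc(OCc2ccccc2)cc1OCc1ccccc1 | intermediate
18 | tert-butyl{[(1R,2R)-2-(allyloxy)-1-[3,4-bis(benzyloxy)phenyl]-3,3-bis[2,4-bis(benzyloxy)-6-fluorophenyl]propyl]oxy}dimethylsilane | CC(C)(C)[Si](C)(C)O[C@H](c1ccc(OCc2ccccc2)c(OCc2ccccc2)c1)[C@H](OCC=C)C(c1c(F)cc(OCc2ccccc2)cc1OCc1ccccc1)c1c(F)cc(OCc2ccccc2)cc1OCc1ccccc1 | intermediate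
19 | (1R,2R)-2-(allyloxy)-1-[3,4-bis(benzyloxy)phenyl]-3,3-bis[2,4-bis(benzyloxy)-6-fluorophenyl]propan-1-ol | O[C@H](c1ccc(OCc2ccccc2)c(OCc2ccccc2)c1)[C@H](OCC=C)C(c1c(F)cc(OCc2ccccc2)cc1OCc1ccccc1)c1c(F)cc(OCc2ccccc2)cc1OCc1ccccc1 | intermediate
20 | potassium (1R,2R)-2-(allyloxy)-1-[3,4-bis(benzyloxy)phenyl]-3,3-bis[2,4-bis(benzyloxy)-6-fluorophenyl]propan-1-olate | [K+].[O-][C@H](c1ccc(OCc2ccccc2)c(OCc2ccccc2)c1)[C@H](OCC=C)C(c1c(F)cc(OCc2ccccc2)cc1OCc1ccccc1)c1c(F)cc(OCc2ccccc2)cc1OCc1ccccc1 | intermediate
21 | (2R,3R,4R)-3-(allyloxy)-5,7-bis(benzyloxy)-2-[3,4-bis(benzyloxy)phenyl]-4-[2,4-bis(benzyloxy)-6-fluorophenyl]chromane | C=CCO[C@@H]1[C@@H](c2c(OCc3ccccc3)cc(OCc3ccccc3)cc2F)c2c(OCc3ccccc3)cc(OCc3ccccc3)cc2O[C@@H]1c1ccc(OCc2ccccc2)c(OCc2ccccc2)c1 | intermediate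
22 | 3,4,5-tris(benzyloxy)benzaldehyde | O=Cc1cc(OCc2ccccc2)c(OCc2ccccc2)c(OCc2ccccc2)c1 | starting material
23 | dibutylboron aldolate of 24 | CCCCB(CCCC)O[C@H](c1cc(OCc2ccccc2)c(OCc2ccccc2)c(OCc2ccccc2)c1)[C@H](OCC=C)C(=O)N1[C@@H](Cc2ccccc2)COC1=O | intermediate
24 | (S)-3-[(2S,3R)-2-(allyloxy)-3-hydroxy-3-[3,4,5-tris(benzyloxy)phenyl]propanoyl]-4-benzyloxazolidin-2-one | O[C@H](c1cc(OCc2ccccc2)c(OCc2ccccc2)c(OCc2ccccc2)c1)[C@H](OCC=C)C(=O)N1[C@@H](Cc2ccccc2)COC1=O | intermediate
25 | (S)-3-[(2S,3R)-2-(allyloxy)-3-[(tert-butyldimethylsilyl)oxy]-3-[3,4,5-tris(benzyloxy)phenyl]propanoyl]-4-benzyloxazolidin-2-one | CC(C)(C)[Si](C)(C)O[C@H](c1cc(OCc2ccccc2)c(OCc2ccccc2)c(OCc2ccccc2)c1)[C@H](OCC=C)C(=O)N1[C@@H](Cc2ccccc2)COC1=O | intermediate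
26 | methyl (2S,3R)-2-(allyloxy)-3-[(tert-butyldimethylsilyl)oxy]-3-[3,4,5-tris(benzyloxy)phenyl]propanoate | CC(C)(C)[Si](C)(C)O[C@H](c1cc(OCc2ccccc2)c(OCc2ccccc2)c(OCc2ccccc2)c1)[C@H](OCC=C)C(=O)OC | intermediate
27 | (2S,3R)-2-(allyloxy)-3-[(tert-butyldimethylsilyl)oxy]-3-[3,4,5-tris(benzyloxy)phenyl]propanal | CC(C)(C)[Si](C)(C)O[C@H](c1cc(OCc2ccccc2)c(OCc2ccccc2)c(OCc2ccccc2)c1)[C@H](OCC=C)C=O | intermediate
28 | ring D aryllithium of 21 (lithium on the carbon between fluorine and benzyloxy) | C=CCO[C@@H]1[C@@H](c2c(OCc3ccccc3)cc(OCc3ccccc3)c([Li])c2F)c2c(OCc3ccccc3)cc(OCc3ccccc3)cc2O[C@@H]1c1ccc(OCc2ccccc2)c(OCc2ccccc2)c1 | intermediate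
29 | (2R,3R,4R)-3-(allyloxy)-5,7-bis(benzyloxy)-2-[3,4-bis(benzyloxy)phenyl]-4-{4,6-bis(benzyloxy)-2-fluoro-3-[(2R,3R)-2-(allyloxy)-3-[(tert-butyldimethylsilyl)oxy]-1-hydroxy-3-[3,4,5-tris(benzyloxy)phenyl]propyl]phenyl}chromane, both epimers at the new carbinol carbon | C=CCO[C@@H]1[C@@H](c2c(OCc3ccccc3)cc(OCc3ccccc3)c(C(O)[C@@H](OCC=C)[C@H](O[Si](C)(C)C(C)(C)C)c3cc(OCc4ccccc4)c(OCc4ccccc4)c(OCc4ccccc4)c3)c2F)c2c(OCc3ccccc3)cc(OCc3ccccc3)cc2O[C@@H]1c1ccc(OCc2ccccc2)c(OCc2ccccc2)c1 | intermediate
30 | (2R,3R,4R)-3-(allyloxy)-5,7-bis(benzyloxy)-2-[3,4-bis(benzyloxy)phenyl]-4-{4,6-bis(benzyloxy)-2-fluoro-3-[(2R,3R)-2-(allyloxy)-3-[(tert-butyldimethylsilyl)oxy]-3-[3,4,5-tris(benzyloxy)phenyl]propyl]phenyl}chromane | C=CCO[C@@H]1[C@@H](c2c(OCc3ccccc3)cc(OCc3ccccc3)c(C[C@@H](OCC=C)[C@H](O[Si](C)(C)C(C)(C)C)c3cc(OCc4ccccc4)c(OCc4ccccc4)c(OCc4ccccc4)c3)c2F)c2c(OCc3ccccc3)cc(OCc3ccccc3)cc2O[C@@H]1c1ccc(OCc2ccccc2)c(OCc2ccccc2)c1 | intermediate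
31 | (2R,3R,4R)-3-(allyloxy)-5,7-bis(benzyloxy)-2-[3,4-bis(benzyloxy)phenyl]-4-{4,6-bis(benzyloxy)-2-fluoro-3-[(2R,3R)-2-(allyloxy)-3-hydroxy-3-[3,4,5-tris(benzyloxy)phenyl]propyl]phenyl}chromane | C=CCO[C@@H]1[C@@H](c2c(OCc3ccccc3)cc(OCc3ccccc3)c(C[C@@H](OCC=C)[C@H](O)c3cc(OCc4ccccc4)c(OCc4ccccc4)c(OCc4ccccc4)c3)c2F)c2c(OCc3ccccc3)cc(OCc3ccccc3)cc2O[C@@H]1c1ccc(OCc2ccccc2)c(OCc2ccccc2)c1 | intermediate
32 | potassium alkoxide of 31 | [K+].C=CCO[C@@H]1[C@@H](c2c(OCc3ccccc3)cc(OCc3ccccc3)c(C[C@@H](OCC=C)[C@H]([O-])c3cc(OCc4ccccc4)c(OCc4ccccc4)c(OCc4ccccc4)c3)c2F)c2c(OCc3ccccc3)cc(OCc3ccccc3)cc2O[C@@H]1c1ccc(OCc2ccccc2)c(OCc2ccccc2)c1 | intermediate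
33 | (2R,3R,4R)-3-(allyloxy)-4-[(2R,3R)-3-(allyloxy)-5,7-bis(benzyloxy)-2-[3,4,5-tris(benzyloxy)phenyl]chroman-8-yl]-5,7-bis(benzyloxy)-2-[3,4-bis(benzyloxy)phenyl]chromane | C=CCO[C@@H]1[C@@H](c2c(OCc4ccccc4)cc(OCc4ccccc4)c3c2O[C@H](c2cc(OCc4ccccc4)c(OCc4ccccc4)c(OCc4ccccc4)c2)[C@H](OCC=C)C3)c2c(OCc4ccccc4)cc(OCc4ccccc4)cc2O[C@@H]1c1ccc(OCc2ccccc2)c(OCc2ccccc2)c1 | intermediate
34 | bis(prop-1-enyl) ether corresponding to 33 (double-bond geometry not defined) | CC=CO[C@@H]1[C@@H](c2c(OCc4ccccc4)cc(OCc4ccccc4)c3c2O[C@H](c2cc(OCc4ccccc4)c(OCc4ccccc4)c(OCc4ccccc4)c2)[C@H](OC=CC)C3)c2c(OCc4ccccc4)cc(OCc4ccccc4)cc2O[C@@H]1c1ccc(OCc2ccccc2)c(OCc2ccccc2)c1 | intermediate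
35 | (2R,3R,4R)-5,7-bis(benzyloxy)-2-[3,4-bis(benzyloxy)phenyl]-4-[(2R,3R)-5,7-bis(benzyloxy)-3-hydroxy-2-[3,4,5-tris(benzyloxy)phenyl]chroman-8-yl]chroman-3-ol | O[C@@H]1[C@@H](c2c(OCc4ccccc4)cc(OCc4ccccc4)c3c2O[C@H](c2cc(OCc4ccccc4)c(OCc4ccccc4)c(OCc4ccccc4)c2)[C@H](O)C3)c2c(OCc4ccccc4)cc(OCc4ccccc4)cc2O[C@@H]1c1ccc(OCc2ccccc2)c(OCc2ccccc2)c1 | intermediate
36 | 3,4,5-tris(benzyloxy)benzoic acid | OC(=O)c1cc(OCc2ccccc2)c(OCc2ccccc2)c(OCc2ccccc2)c1 | starting material
37 | 3,3'-bis[3,4,5-tris(benzyloxy)benzoate] of 35 | O=C(O[C@@H]1[C@@H](c2c(OCc4ccccc4)cc(OCc4ccccc4)c3c2O[C@H](c2cc(OCc4ccccc4)c(OCc4ccccc4)c(OCc4ccccc4)c2)[C@H](OC(=O)c2cc(OCc4ccccc4)c(OCc4ccccc4)c(OCc4ccccc4)c2)C3)c2c(OCc4ccccc4)cc(OCc4ccccc4)cc2O[C@@H]1c1ccc(OCc2ccccc2)c(OCc2ccccc2)c1)c1cc(OCc2ccccc2)c(OCc2ccccc2)c(OCc2ccccc2)c1 | intermediate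
38 | epicatechin 3-O-gallate-(4β→8)-epigallocatechin 3-O-gallate (2R,3R,4R;2'R,3'R) | O=C(O[C@@H]1[C@@H](c2c(O)cc(O)c3c2O[C@H](c2cc(O)c(O)c(O)c2)[C@H](OC(=O)c2cc(O)c(O)c(O)c2)C3)c2c(O)cc(O)cc2O[C@@H]1c1ccc(O)c(O)c1)c1cc(O)c(O)c(O)c1 | target

## Step count and risks

Total step count: 20 steps. Longest linear sequence: 15 steps (steps 2 to 9, then 14 to 20).

**Step 9 (key step).** The most likely failure is insufficient discrimination between the two aryl rings in the ring-closing transition state, which would give both C4 epimers. A sluggish closure would also allow base-induced isomerisation of the allyl ether. The fallback uses known chemistry, sets out from 13 and returns at 21; it attaches the spectator ring only after ring C exists. Half-reduction of 13 with i-Bu2AlH gives (2S,3R)-2-(allyloxy)-3-[3,4-bis(benzyloxy)phenyl]-3-[(tert-butyldimethylsilyl)oxy]propanal F1. One equivalent of 14 adds to it to give (2R,3R)-2-(allyloxy)-3-[3,4-bis(benzyloxy)phenyl]-1-[2,4-bis(benzyloxy)-6-fluorophenyl]-3-[(tert-butyldimethylsilyl)oxy]propan-1-ol F2 as both C1 epimers. Buffered Bu4NF gives (2S,3R)-2-(allyloxy)-3-[3,4-bis(benzyloxy)phenyl]-1-[2,4-bis(benzyloxy)-6-fluorophenyl]propane-1,3-diol F3. KN(SiMe3)2 then closes ring C by the known single-arene SNAr, in which the other alkoxide cannot reach fluorine, to give (2R,3R)-3-(allyloxy)-5,7-bis(benzyloxy)-2-[3,4-bis(benzyloxy)phenyl]chroman-4-ol F4. Finally BF3·OEt2 at −78 °C ionises C4 in the presence of excess 3. This is the known Lewis-acid arylation of 4-oxygenated 2,3-cis flavans, in which the arene enters trans to the axial O3 substituent; 3 should react through its less hindered carbon ortho to fluorine and para to benzyloxy, giving 21.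

**Step 7.** The most likely failure is loss of the proton on the allyloxy-bearing carbon from the long-lived diarylcarbenium ion, or a hydride shift to it, before the silane reacts. Either would scramble that centre. Ionisation of the benzylic silyl ether is a second possibility. The fallback sets out from 7 and 14 and returns at 19; it needs no hydride reduction and forms the C3–C4 bond from a preformed cation. Two equivalents of 14 and ethyl formate give bis[2,4-bis(benzyloxy)-6-fluorophenyl]methanol F5, and NaH/MeI gives bis[2,4-bis(benzyloxy)-6-fluorophenyl]methyl methyl ether F6. Compound 7 is enolised with TiCl4 and i-Pr2NEt and alkylated with F6 under Lewis-acid activation. This SN1-type alkylation occurs anti to the benzyl group of the auxiliary and gives (S)-3-[(2R)-2-(allyloxy)-3,3-bis[2,4-bis(benzyloxy)-6-fluorophenyl]propanoyl]-4-benzyloxazolidin-2-one F7. LiBH4 gives (2R)-2-(allyloxy)-3,3-bis[2,4-bis(benzyloxy)-6-fluorophenyl]propan-1-ol F8, and Dess–Martin periodinane gives (2R)-2-(allyloxy)-3,3-bis[2,4-bis(benzyloxy)-6-fluorophenyl]propanal F9. Chelation-controlled addition of [3,4-bis(benzyloxy)phenyl]magnesium bromide F10 (from 4-bromo-1,2-bis(benzyloxy)benzene and Mg) in the presence of MgBr2·OEt2 at −78 °C then gives the syn alcohol 19.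

**Step 14.** The most likely failure is proton transfer from the alkoxy aldehyde to the hindered, basic aryllithium, followed by elimination of silanolate. Incomplete metalation of ring D is a second possibility, and if the addition has to be warmed to proceed, the aryllithium can lose LiF to an aryne. The fallback sets out from 26 and 28 and returns at 30; it replaces carbonyl addition by alkylation and so also removes the need for step 15. LiBH4 reduces 26 to (2R,3R)-2-(allyloxy)-3-[(tert-butyldimethylsilyl)oxy]-3-[3,4,5-tris(benzyloxy)phenyl]propan-1-ol F11. Tf2O and 2,6-di-tert-butyl-4-methylpyridine give (2R,3R)-2-(allyloxy)-3-[(tert-butyldimethylsilyl)oxy]-3-[3,4,5-tris(benzyloxy)phenyl]propyl trifluoromethanesulfonate F12. Displacement of the primary triflate by 28 at −78 °C gives 30 directly.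

**Step 6.** The most likely failure is that the one-flask double addition stalls at the hindered ketone, with enolisation next to the allyloxy centre; incomplete or wrong-site metalation of 3 would add to this. The fallback sets out from 3 and 13 and returns at 17; it fixes the metalation site through a halogen and makes the two additions separate operations. NBS in MeCN brominates 3 at the carbon ortho to fluorine and para to a benzyloxy group to give 1,5-bis(benzyloxy)-2-bromo-3-fluorobenzene F13, and bromine–lithium exchange with n-BuLi at −78 °C turns it into 14 free of amine. MeNHOMe·HCl and i-PrMgCl convert 13 into (2S,3R)-2-(allyloxy)-3-[3,4-bis(benzyloxy)phenyl]-3-[(tert-butyldimethylsilyl)oxy]-N-methoxy-N-methylpropanamide F14. One portion of 14 adds to it and stops at the ketone 16, which is isolated. The second aryl group is then introduced with 15 under conditions tuned for the ketone alone, giving 17. If the second addition cannot be achieved at all, the fallback for step 7 bypasses both steps.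

## Further compounds

F1 | step 9 | (2S,3R)-2-(allyloxy)-3-[3,4-bis(benzyloxy)phenyl]-3-[(tert-butyldimethylsilyl)oxy]propanal | CC(C)(C)[Si](C)(C)O[C@H](c1ccc(OCc2ccccc2)c(OCc2ccccc2)c1)[C@H](OCC=C)C=O
F2 | step 9 | (2R,3R)-2-(allyloxy)-3-[3,4-bis(benzyloxy)phenyl]-1-[2,4-bis(benzyloxy)-6-fluorophenyl]-3-[(tert-butyldimethylsilyl)oxy]propan-1-ol (C1 epimers) | CC(C)(C)[Si](C)(C)O[C@H](c1ccc(OCc2ccccc2)c(OCc2ccccc2)c1)[C@H](OCC=C)C(O)c1c(F)cc(OCc2ccccc2)cc1OCc1ccccc1
F3 | step 9 | (2S,3R)-2-(allyloxy)-3-[3,4-bis(benzyloxy)phenyl]-1-[2,4-bis(benzyloxy)-6-fluorophenyl]propane-1,3-diol (C1 epimers) | O[C@H](c1ccc(OCc2ccccc2)c(OCc2ccccc2)c1)[C@H](OCC=C)C(O)c1c(F)cc(OCc2ccccc2)cc1OCc1ccccc1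
F4 | step 9 | (2R,3R)-3-(allyloxy)-5,7-bis(benzyloxy)-2-[3,4-bis(benzyloxy)phenyl]chroman-4-ol (C4 epimers) | C=CCO[C@@H]1C(O)c2c(OCc3ccccc3)cc(OCc3ccccc3)cc2O[C@@H]1c1ccc(OCc2ccccc2)c(OCc2ccccc2)c1
F5 | step 7 | bis[2,4-bis(benzyloxy)-6-fluorophenyl]methanol | OC(c1c(F)cc(OCc2ccccc2)cc1OCc1ccccc1)c1c(F)cc(OCc2ccccc2)cc1OCc1ccccc1
F6 | step 7 | bis[2,4-bis(benzyloxy)-6-fluorophenyl]methyl methyl ether | COC(c1c(F)cc(OCc2ccccc2)cc1OCc1ccccc1)c1c(F)cc(OCc2ccccc2)cc1OCc1ccccc1
F7 | step 7 | (S)-3-[(2R)-2-(allyloxy)-3,3-bis[2,4-bis(benzyloxy)-6-fluorophenyl]propanoyl]-4-benzyloxazolidin-2-one | O=C([C@H](OCC=C)C(c1c(F)cc(OCc2ccccc2)cc1OCc1ccccc1)c1c(F)cc(OCc2ccccc2)cc1OCc1ccccc1)N1[C@@H](Cc2ccccc2)COC1=O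
F8 | step 7 | (2R)-2-(allyloxy)-3,3-bis[2,4-bis(benzyloxy)-6-fluorophenyl]propan-1-ol | OC[C@H](OCC=C)C(c1c(F)cc(OCc2ccccc2)cc1OCc1ccccc1)c1c(F)cc(OCc2ccccc2)cc1OCc1ccccc1
F9 | step 7 | (2R)-2-(allyloxy)-3,3-bis[2,4-bis(benzyloxy)-6-fluorophenyl]propanal | O=C[C@H](OCC=C)C(c1c(F)cc(OCc2ccccc2)cc1OCc1ccccc1)c1c(F)cc(OCc2ccccc2)cc1OCc1ccccc1
F10 | step 7 | [3,4-bis(benzyloxy)phenyl]magnesium bromide | Br[Mg]c1ccc(OCc2ccccc2)c(OCc2ccccc2)c1
F11 | step 14 | (2R,3R)-2-(allyloxy)-3-[(tert-butyldimethylsilyl)oxy]-3-[3,4,5-tris(benzyloxy)phenyl]propan-1-ol | CC(C)(C)[Si](C)(C)O[C@H](c1cc(OCc2ccccc2)c(OCc2ccccc2)c(OCc2ccccc2)c1)[C@H](OCC=C)CO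
F12 | step 14 | (2R,3R)-2-(allyloxy)-3-[(tert-butyldimethylsilyl)oxy]-3-[3,4,5-tris(benzyloxy)phenyl]propyl trifluoromethanesulfonate | CC(C)(C)[Si](C)(C)O[C@H](c1cc(OCc2ccccc2)c(OCc2ccccc2)c(OCc2ccccc2)c1)[C@H](OCC=C)COS(=O)(=O)C(F)(F)F
F13 | step 6 | 1,5-bis(benzyloxy)-2-bromo-3-fluorobenzene | Brc1c(F)cc(OCc2ccccc2)cc1OCc1ccccc1
F14 | step 6 | (2S,3R)-2-(allyloxy)-3-[3,4-bis(benzyloxy)phenyl]-3-[(tert-butyldimethylsilyl)oxy]-N-methoxy-N-methylpropanamide | CC(C)(C)[Si](C)(C)O[C@H](c1ccc(OCc2ccccc2)c(OCc2ccccc2)c1)[C@H](OCC=C)C(=O)N(C)OC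
A1 | alternative 1 | bis-cis-epoxide with oxiranes at C2/C3 and C2'/C3', ring A and ring D phenols as tert-butyldimethylsilyl ethers | c9ccccc9COc1ccc([C@@H]2O[C@@H]2[C@@H](c3c(OCc9ccccc9)cc(OCc9ccccc9)c(C[C@H]5O[C@H]5c6cc(OCc9ccccc9)c(OCc9ccccc9)c(OCc9ccccc9)c6)c3O[Si](C)(C)C(C)(C)C)c4c(OCc9ccccc9)cc(OCc9ccccc9)cc4O[Si](C)(C)C(C)(C)C)cc1OCc9ccccc9
A2 | alternative 1 | bis-(Z)-alkene precursor of A1 with C4 already configured | c9ccccc9COc1ccc(/C=C\[C@@H](c3c(OCc9ccccc9)cc(OCc9ccccc9)c(C/C=C\c6cc(OCc9ccccc9)c(OCc9ccccc9)c(OCc9ccccc9)c6)c3O[Si](C)(C)C(C)(C)C)c4c(OCc9ccccc9)cc(OCc9ccccc9)cc4O[Si](C)(C)C(C)(C)C)cc1OCc9ccccc9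
A3 | alternative 2 | 2-substituted phloroglucinol (ring A) with open ring C, O3 as tert-butyldimethylsilyl ether, O2 as triethylsilyl ether, lower flavan complete | Oc4cc(O)c([C@H](c2c(OCc9ccccc9)cc(OCc9ccccc9)c3c2O[C@H](c6cc(OCc9ccccc9)c(OCc9ccccc9)c(OCc9ccccc9)c6)[C@H](O[Si](C)(C)C(C)(C)C)C3)[C@@H](O[Si](C)(C)C(C)(C)C)[C@@H](O[Si](CC)(CC)CC)c5ccc(OCc9ccccc9)c(OCc9ccccc9)c5)c(O)c4
A4 | alternative 2 | open-chain methyl 3,5-dioxononanoate carrying the lower flavan on C7, a silyloxy group on C8 and the silyloxy/ring B pair on C9 | COC(=O)CC(=O)CC(=O)C[C@H](c2c(OCc9ccccc9)cc(OCc9ccccc9)c3c2O[C@H](c6cc(OCc9ccccc9)c(OCc9ccccc9)c(OCc9ccccc9)c6)[C@H](O[Si](C)(C)C(C)(C)C)C3)[C@@H](O[Si](C)(C)C(C)(C)C)[C@@H](O[Si](CC)(CC)CC)c5ccc(OCc9ccccc9)c(OCc9ccccc9)c5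
A5 | alternative 3 | 2-hydroxyflavan 3-gallate hemiketal carrying the lower unit at C4 (anomers at C2) | O=C(O[C@@H]1[C@@H](c2c(OCc9ccccc9)cc(OCc9ccccc9)c3c2O[C@H](c6cc(OCc9ccccc9)c(OCc9ccccc9)c(OCc9ccccc9)c6)[C@H](O[Si](C)(C)C(C)(C)C)C3)c4c(OCc9ccccc9)cc(OCc9ccccc9)cc4OC1(O)c5ccc(OCc9ccccc9)c(OCc9ccccc9)c5)c7cc(OCc9ccccc9)c(OCc9ccccc9)c(OCc9ccccc9)c7
A6 | alternative 3 | diaryl carbinol joining a 2-hydroxy-4,6-bis(benzyloxy)phenyl ring (ring A) to C8' of the silylated lower flavan | OC(c4c(OCc9ccccc9)cc(OCc9ccccc9)cc4O)c2c(OCc9ccccc9)cc(OCc9ccccc9)c3c2O[C@H](c6cc(OCc9ccccc9)c(OCc9ccccc9)c(OCc9ccccc9)c6)[C@H](O[Si](C)(C)C(C)(C)C)C3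
A7 | alternative 3 | 2-[3,4-bis(benzyloxy)phenyl]-2-oxoethyl 3,4,5-tris(benzyloxy)benzoate | O=C(COC(=O)c7cc(OCc9ccccc9)c(OCc9ccccc9)c(OCc9ccccc9)c7)c5ccc(OCc9ccccc9)c(OCc9ccccc9)c5
A8 | alternative 3 | ring A ortho-quinone methide derived from A6 | O=C1C=C(OCc9ccccc9)C=C(OCc9ccccc9)C1=Cc2c(OCc9ccccc9)cc(OCc9ccccc9)c3c2O[C@H](c6cc(OCc9ccccc9)c(OCc9ccccc9)c(OCc9ccccc9)c6)[C@H](O[Si](C)(C)C(C)(C)C)C3
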